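**Retrosynthetic overview** (locants follow the pyrano[3,2-b]pyran numbering of the target: O-1, C-2 lactone C=O, C-3, C-4 carbinol, C-4a quaternary, O-5, C-6, C-7 acyloxy carbon, C-8, C-8a)

1. The side-chain ester at O-7 is disconnected to the bicyclic diol lactone and (2E)-4-oxooct-2-enoic acid (aldol condensation of hexan-2-one with glyoxylic acid).
2. C-3 and C-4 are set last, by syn-hydrogenation of the enol of a β-keto lactone from the face opposite the axial C-4a methyl. That lactone comes from a triol by oxidative lactonisation, and the triol from an oxygen-bridged tricycle by excision of a temporary two-carbon etheno bridge (ozonolysis, double Baeyer–Villiger, reduction).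
3. Key disconnection: C-2–C-3 and C-4a–C-8a together, by an intramolecular (4+3) cycloaddition of an oxyallyl cation (C-3/C-4/C-4a, carbonyl at C-4) with a furan whose two α-carbons become C-2 and C-8a. It dearomatises the furan and closes ring B and the bridged carbocycle that holds all six atoms of the lactone ring.
4. Enabling feature: in the lactone ring O-1 is flanked by C-2 and C-8a (a C–O–C unit, the furan), and the other three ring carbons are a 2-oxygenated three-carbon unit (the oxyallyl). Its terminus C-4a carries the ring-B ether oxygen O-5, which stabilises the cation and tethers it to the furan through C-6, C-7 and C-8.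
5. The cation precursor is an α-chloro-α′-alkoxy ketone built from a three-stereocentre alcohol (Sharpless kinetic resolution, epoxide opening by 2-furyllithium, etherification, EtLi, chlorination). Ring order: ring B and the bridged carbocycle in step 8, then the lactone ring in step 12.

Key step: step 8

Remark on stereochemistry: the cycloadduct and the compounds derived from it up to the hydroxy lactone are drawn as the diastereomer expected to predominate. At the centres that become C-3, C-4 and C-8a any epimer serves, because these centres are reset later.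
Remark on mixtures: the ether acid, the ethyl ketone and the chloro ketone are used as diastereomer mixtures at the carbons α to the carbonyl, because these centres become planar in the key step.

Step 1
Reactants: 1 (±)-(E)-pent-3-en-2-ol
Product: 2 (2S,3S,4S)-3,4-epoxypentan-2-ol
Conditions: Ti(OiPr)4 (0.1 equiv), L-(+)-diisopropyl tartrate (0.15 equiv), t-BuOOH (0.45 equiv), 4 Å MS, CH2Cl2, −20 °C
Reagents that add atoms: tert-butyl hydroperoxide, CC(C)(C)OO
Why: Sharpless kinetic resolution (asymmetric epoxidation of a secondary allylic alcohol): with the L-(+)-tartrate the (S)-alcohol should be epoxidised much faster and give the erythro epoxy alcohol, which fixes by reagent control the centres that become C-6, C-7 and (after inversion in step 3) C-8, while the unreacted (R)-alcohol is separated.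

Step 2
Reactants: 2 (2S,3S,4S)-3,4-epoxypentan-2-ol
Product: 3 triisopropylsilyl ether of 2
Conditions: TIPSOTf, 2,6-lutidine, CH2Cl2, −78 → 0 °C
Reagents that add atoms: triisopropylsilyl trifluoromethanesulfonate, CC(C)[Si](OS(=O)(=O)C(F)(F)F)(C(C)C)C(C)C
Why: Silyl ether formation with a bulky, migration-resistant group blocks Payne rearrangement during the epoxide opening and allows the neighbouring hydroxyl to be benzylated later without silyl migration.

Step 3
Reactants: 3 triisopropylsilyl ether of 2; 4 furan
Product: 6 (2R,3R,4S)-2-(furan-2-yl)-4-[(triisopropylsilyl)oxy]pentan-3-ol, via 2-furyllithium 5 (not isolated)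
Conditions: 4, n-BuLi, THF, −78 → 0 °C; then BF3·OEt2, 3, −78 °C
Reagents that add atoms: none
Why: BF3-assisted SN2 opening of an epoxide by an organolithium should occur with inversion at the methyl-bearing carbon remote from the hindered, inductively deactivating silyloxy carbon, which sets the future C-8 anti to the C-7 hydroxyl.

Step 4
Reactants: 6 (2R,3R,4S)-2-(furan-2-yl)-4-[(triisopropylsilyl)oxy]pentan-3-ol
Product: 8 (2S,3R,4R)-3-(benzyloxy)-4-(furan-2-yl)pentan-2-ol, via benzyl ether 7 (not isolated)
Conditions: NaH, BnBr, n-Bu4NI (cat.), THF/DMF, 0 °C → rt; then n-Bu4NF, THF, rt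
Reagents that add atoms: benzyl bromide, BrCc1ccccc1
Why: Williamson benzylation followed by fluoride desilylation in one pot exchanges the protecting groups so that the C-7 oxygen stays masked to the end and the C-6 hydroxyl is free to become the ring oxygen O-5, without touching a stereocentre.

Step 5
Reactants: 8 (2S,3R,4R)-3-(benzyloxy)-4-(furan-2-yl)pentan-2-ol; 9 (±)-2-bromopropanoic acid
Product: 10 2-{[(2S,3R,4R)-3-(benzyloxy)-4-(furan-2-yl)pentan-2-yl]oxy}propanoic acid
Conditions: NaH (3 equiv), THF, 0 → 60 °C; aqueous work-up at pH 4
Reagents that add atoms: none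
Why: Williamson etherification of the alkoxide with the α-bromo carboxylate (SN2, the carboxylate suppressing elimination and enolisation) is the standard way to lactyl ethers of hindered secondary alcohols, and the new centre (future C-4a) is left as a mixture on purpose.

Step 6
Reactants: 10 2-{[(2S,3R,4R)-3-(benzyloxy)-4-(furan-2-yl)pentan-2-yl]oxy}propanoic acid; 11 ethyllithium
Product: 12 2-{[(2S,3R,4R)-3-(benzyloxy)-4-(furan-2-yl)pentan-2-yl]oxy}pentan-3-one
Conditions: EtLi (2.5 equiv), Et2O, −78 → −10 °C; then H2O
Reagents that add atoms: none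
Why: Ketone synthesis from a carboxylate and an organolithium (the gem-diolate resists a second addition and collapses on work-up) installs the future C-3 and its methyl group, the low temperature keeping metalation of the free furan α-position slow.

Step 7
Reactants: 12 2-{[(2S,3R,4R)-3-(benzyloxy)-4-(furan-2-yl)pentan-2-yl]oxy}pentan-3-one
Product: 14 2-chloro-4-{[(2S,3R,4R)-3-(benzyloxy)-4-(furan-2-yl)pentan-2-yl]oxy}pentan-3-one, via lithium enolate 13 (not isolated)
Conditions: LiN(iPr)2 (1.1 equiv), THF, −78 °C; then CF3SO2Cl, −78 °C
Reagents that add atoms: trifluoromethanesulfonyl chloride, ClS(=O)(=O)C(F)(F)F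
Why: Kinetic deprotonation should take place at the unhindered CH2 of the ethyl group and not at the alkoxy-bearing methine, and enolate chlorination with triflyl chloride (a positive-chlorine donor that spares the furan) gives the α′-chloro ketone as a diastereomer mixture that needs no control.

Step 8
Reactants: 14 2-chloro-4-{[(2S,3R,4R)-3-(benzyloxy)-4-(furan-2-yl)pentan-2-yl]oxy}pentan-3-one
Product: 16 tricyclic (4+3) cycloadduct ketone, via oxyallyl cation 15 (not isolated)
Conditions: Et3N (3 equiv), CF3CH2OH (0.01 M), 0 °C → rt
Reagents that add atoms: none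
Why: Et3N enolises 14 towards the alkoxy-bearing carbon and chloride leaves in the ionising solvent to give the planar oxyallyl cation 15, stabilised by the ether oxygen (future O-5), which adds across the two α-carbons of the tethered furan in a (4+3) cycloaddition that forms C-4a–C-8a and C-2–C-3 in one operation and dearomatises the furan. The closest known reaction type is the base-induced (4+3) cycloaddition of α-halo ketones with furans in trifluoroethanol, in its intramolecular form and with alkoxy-substituted oxyallyl cations. Ring B closes first by 6-endo-trig attack of the substituted furan carbon on the oxocarbenium carbon, and the second bond closes the seven-membered carbocycle onto the furan-derived oxocarbenium ion, whose oxygen bridge completes the six-membered O–C–C–C–C–C ring that becomes the lactone. All four diastereomers of 14 converge on the same cation, so the new quaternary centre C-4a is set only by the chair-like transition state of ring B, with the three tether substituents equatorial and the (E)-oxocarbenium geometry placing the enol carbon equatorial and the methyl axial; the two bridgeheads follow from suprafacial addition to one furan face, and the α-methyl centre is drawn as the equatorial epimer reached under the basic conditions. The step needs site selectivity (bonding at the substituted furan carbon, secured by the four-atom tether and high dilution) and facial selectivity at C-4a (secured by the three equatorial tether substituents), whereas the bridgehead that becomes C-8a and the carbons that become C-3 and C-4 need no control, because steps 11 to 13 reset them.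

Step 9
Reactants: 16 tricyclic (4+3) cycloadduct ketone
Product: 17 tricyclic alcohol
Conditions: NaBH4, MeOH, 0 °C
Reagents that add atoms: none
Why: Hydride reduction of the ketone, expected mainly from the face away from the etheno bridge, removes the β-dicarbonyl relationship before the bridge is cleaved, and the carbinol configuration is immaterial because this centre is re-oxidised in step 12.

Step 10
Reactants: 17 tricyclic alcohol
Product: 18 dialdehyde
Conditions: O3, CH2Cl2, −78 °C; then Me2S, −78 °C → rt
Reagents that add atoms: ozone, [O-][O+]=O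
Why: Ozonolysis with reductive work-up cleaves the strained alkene of the temporary two-carbon bridge and leaves a cis-2,6-diformyl tetrahydropyran in which each formyl group sits on an oxygen-bearing carbon.

Step 11
Reactants: 18 dialdehyde
Product: 21 triol, via bis(formate) 19 (not isolated), via keto aldehyde 20 (not isolated)
Conditions: mCPBA, CH2Cl2, 0 °C → rt; then NaBH4, MeOH, 0 °C
Reagents that add atoms: 3-chloroperoxybenzoic acid, OOC(=O)c1cccc(Cl)c1
Why: Baeyer–Villiger oxidation of the two α-alkoxy aldehydes (the oxygen-substituted carbons migrate) turns both bridge carbons into formates, whose methanolysis unravels the double hemiacetal to a keto aldehyde that is reduced at once, the ring ketone being attacked axially, anti to the axial methyl on the neighbouring quaternary carbon, which sets C-8a with an equatorial hydroxyl.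

Step 12
Reactants: 21 triol
Product: 23 β-keto lactone (enol form), via hydroxy lactone 22 (not isolated)
Conditions: TEMPO (cat.), PhI(OAc)2, CH2Cl2, rt; then Dess–Martin periodinane, rt
Reagents that add atoms: none
Why: TEMPO-mediated oxidation is selective for the primary alcohol and carries the resulting δ-lactol on to the trans-fused δ-lactone (oxidative lactonisation of a 1,5-diol), after which Dess–Martin oxidation of the remaining hindered carbinol gives the β-keto lactone, whose enolisation erases the configurations at C-3 and C-4.

Step 13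
Reactants: 23 β-keto lactone (enol form)
Product: 24 (3R,4S,4aR,6S,7R,8R,8aS)-7-(benzyloxy)-4-hydroxy-3,4a,6,8-tetramethylhexahydropyrano[3,2-b]pyran-2(3H)-one
Conditions: H2 (50 bar), Raney Ni, EtOAc, rt
Reagents that add atoms: none
Why: Heterogeneous syn-hydrogenation of the enol of a 3-alkyl-4-hydroxy-5,6-dihydropyran-2-one, a known route to cis-3-alkyl-4-hydroxy δ-lactones, should deliver both hydrogens from the face opposite the axial C-4a methyl and so set C-3 and C-4 with methyl, hydroxyl and angular methyl all cis.

Step 14
Reactants: 24 (3R,4S,4aR,6S,7R,8R,8aS)-7-(benzyloxy)-4-hydroxy-3,4a,6,8-tetramethylhexahydropyrano[3,2-b]pyran-2(3H)-one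
Product: 25 (3R,4S,4aR,6S,7R,8R,8aS)-4,7-dihydroxy-3,4a,6,8-tetramethylhexahydropyrano[3,2-b]pyran-2(3H)-one
Conditions: H2 (1 atm), Pd(OH)2/C, EtOAc, rt
Reagents that add atoms: none
Why: Hydrogenolysis of the benzyl ether frees the C-7 hydroxyl under neutral conditions that leave the lactone and its epimerisable α-centre untouched.

Step 15
Reactants: 26 hexan-2-one; 27 glyoxylic acid monohydrate
Product: 28 (2E)-4-oxooct-2-enoic acid
Conditions: pyrrolidine, AcOH, MeOH, 60 °C
Reagents that add atoms: none
Why: Amine-mediated aldol condensation (the enamine formed on the methyl side of the ketone adds to glyoxylic acid and the aldol dehydrates) gives the thermodynamically favoured (E)-4-oxo-2-enoic acid.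

Step 16
Reactants: 25 (3R,4S,4aR,6S,7R,8R,8aS)-4,7-dihydroxy-3,4a,6,8-tetramethylhexahydropyrano[3,2-b]pyran-2(3H)-one; 28 (2E)-4-oxooct-2-enoic acid
Product: 29 target
Conditions: 2-methyl-6-nitrobenzoic anhydride, DMAP (cat.), Et3N, CH2Cl2, 0 °C → rt
Reagents that add atoms: none
Why: Shiina esterification through the mixed anhydride should acylate the equatorial C-7 hydroxyl, flanked only by two CH(CH3) groups, in preference to the C-4 hydroxyl, which is shielded by the quaternary C-4a and the cis C-3 methyl, and it affects no stereocentre.

**Compound list**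

1 | (±)-(E)-pent-3-en-2-ol | C/C=C/C(C)O | starting material
2 | (2S,3S,4S)-3,4-epoxypentan-2-ol | C[C@H](O)[C@@H]1O[C@H]1C | intermediate
3 | triisopropylsilyl ether of 2 (configuration unchanged) | C[C@H](O[Si](C(C)C)(C(C)C)C(C)C)[C@@H]1O[C@H]1C | intermediate
4 | furan | c1ccoc1 | starting material
5 | 2-furyllithium | [Li]c1ccco1 | intermediate
6 | (2R,3R,4S)-2-(furan-2-yl)-4-[(triisopropylsilyl)oxy]pentan-3-ol | C[C@H](O[Si](C(C)C)(C(C)C)C(C)C)[C@H](O)[C@@H](C)c1ccco1 | intermediate
7 | (2R,3R,4S)-3-(benzyloxy)-2-(furan-2-yl)-4-[(triisopropylsilyl)oxy]pentane | C[C@H](O[Si](C(C)C)(C(C)C)C(C)C)[C@H](OCc1ccccc1)[C@@H](C)c1ccco1 | intermediate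
8 | (2S,3R,4R)-3-(benzyloxy)-4-(furan-2-yl)pentan-2-ol | C[C@H](O)[C@H](OCc1ccccc1)[C@@H](C)c1ccco1 | intermediate
9 | (±)-2-bromopropanoic acid | CC(Br)C(=O)O | starting material
10 | 2-{[(2S,3R,4R)-3-(benzyloxy)-4-(furan-2-yl)pentan-2-yl]oxy}propanoic acid (both epimers at C-2 of the acid) | C[C@H](OC(C)C(=O)O)[C@H](OCc1ccccc1)[C@@H](C)c1ccco1 | intermediate
11 | ethyllithium | [Li]CC | starting material
12 | 2-{[(2S,3R,4R)-3-(benzyloxy)-4-(furan-2-yl)pentan-2-yl]oxy}pentan-3-one (both epimers at C-2) | C[C@H](OC(C)C(=O)CC)[C@H](OCc1ccccc1)[C@@H](C)c1ccco1 | intermediate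
13 | lithium (Z)-enolate of 12, formed on the ethyl side | C/C=C(\O[Li])C(C)O[C@@H](C)[C@H](OCc1ccccc1)[C@@H](C)c1ccco1 | intermediate
14 | 2-chloro-4-{[(2S,3R,4R)-3-(benzyloxy)-4-(furan-2-yl)pentan-2-yl]oxy}pentan-3-one (four diastereomers at C-2 and C-4) | C[C@H](OC(C)C(=O)C(C)Cl)[C@H](OCc1ccccc1)[C@@H](C)c1ccco1 | intermediate
15 | alkoxy-stabilised oxyallyl cation from 14 (zwitterion form, oxocarbenium on the ether oxygen) | C/C=C(\[O-])C(C)=[O+][C@@H](C)[C@H](OCc1ccccc1)[C@@H](C)c1ccco1 | intermediate
16 | (4+3) cycloadduct: 2,4-dimethyl-8-oxabicyclo[3.2.1]oct-6-en-3-one whose position 4 (quaternary, axial methyl) and bridgehead 5 are linked by O–CH(CH3)–CH(OBn)–CH(CH3) (ring B, trans-fused to the pyranone ring, three substituents equatorial); methyl at position 2 equatorial | [C@@H]12C=C[C@]3(O1)[C@H](C)[C@@H](OCc1ccccc1)[C@H](C)O[C@]3(C)C(=O)[C@@H]2C | intermediate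
17 | 3-ol of 16 (hydroxyl axial, on the side of the etheno bridge) | [C@@H]12C=C[C@]3(O1)[C@H](C)[C@@H](OCc1ccccc1)[C@H](C)O[C@]3(C)[C@H](O)[C@@H]2C | intermediate
18 | dialdehyde from 17: cis-2,6-diformyl tetrahydropyran (4-hydroxy, 3,5-dimethyl) fused to ring B | O=C[C@@H]1O[C@@]2(C=O)[C@H](C)[C@@H](OCc3ccccc3)[C@H](C)O[C@]2(C)[C@H](O)[C@@H]1C | intermediate
19 | bis(formate): both formyl groups of 18 replaced by formyloxy with retention | O=CO[C@@H]1O[C@@]2(OC=O)[C@H](C)[C@@H](OCc3ccccc3)[C@H](C)O[C@]2(C)[C@H](O)[C@@H]1C | intermediate
20 | keto aldehyde: 3-hydroxy-2-methyl-3-[5-(benzyloxy)-2,4,6-trimethyl-3-oxooxan-2-yl]propanal | C[C@H](C=O)[C@@H](O)[C@@]1(C)O[C@@H](C)[C@H](OCc2ccccc2)[C@@H](C)C1=O | intermediate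
21 | triol: 5-(benzyloxy)-2-(1,3-dihydroxy-2-methylpropyl)-2,4,6-trimethyloxan-3-ol (2-methyl axial; 3-OH, 4-methyl, 5-OBn, 6-methyl equatorial) | C[C@H](CO)[C@@H](O)[C@@]1(C)O[C@@H](C)[C@H](OCc2ccccc2)[C@@H](C)[C@@H]1O | intermediate
22 | (3S,4R,4aR,6S,7R,8R,8aS)-7-(benzyloxy)-4-hydroxy-3,4a,6,8-tetramethylhexahydropyrano[3,2-b]pyran-2(3H)-one (C-3 and C-4 epimer of 24) | C(c3ccccc3)O[C@@H]1[C@@H](C)[C@@H]2OC(=O)[C@@H](C)[C@@H](O)[C@@]2(C)O[C@H]1C | intermediate
23 | enol form of the β-keto lactone: 7-(benzyloxy)-4-hydroxy-3,4a,6,8-tetramethyl-4a,7,8,8a-tetrahydropyrano[3,2-b]pyran-2(6H)-one (the five remaining stereocentres arranged as in 24) | C(c3ccccc3)O[C@@H]1[C@@H](C)[C@@H]2OC(=O)C(C)=C(O)[C@@]2(C)O[C@H]1C | intermediate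
24 | (3R,4S,4aR,6S,7R,8R,8aS)-7-(benzyloxy)-4-hydroxy-3,4a,6,8-tetramethylhexahydropyrano[3,2-b]pyran-2(3H)-one | C(c3ccccc3)O[C@@H]1[C@@H](C)[C@@H]2OC(=O)[C@H](C)[C@H](O)[C@@]2(C)O[C@H]1C | intermediate
25 | (3R,4S,4aR,6S,7R,8R,8aS)-4,7-dihydroxy-3,4a,6,8-tetramethylhexahydropyrano[3,2-b]pyran-2(3H)-one | O[C@@H]1[C@@H](C)[C@@H]2OC(=O)[C@H](C)[C@H](O)[C@@]2(C)O[C@H]1C | intermediate
26 | hexan-2-one | CCCCC(C)=O | starting material
27 | glyoxylic acid monohydrate | OC(O)C(=O)O | starting material
28 | (2E)-4-oxooct-2-enoic acid | CCCCC(=O)/C=C/C(=O)O | intermediate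
29 | (3R,4S,4aR,6S,7R,8R,8aS)-4-hydroxy-3,4a,6,8-tetramethyl-2-oxooctahydropyrano[3,2-b]pyran-7-yl (2E)-4-oxooct-2-enoate | CCCCC(=O)/C=C/C(=O)O[C@@H]1[C@@H](C)[C@@H]2OC(=O)[C@H](C)[C@H](O)[C@@]2(C)O[C@H]1C | target

**Step count and risks**

Total step count: 16. Longest linear sequence: 15 steps (steps 1 to 14 and 16; step 15 is a one-step side branch).

Steps most likely to fail:

Step 8. The cycloaddition has to close a six-membered ring at a fully substituted cation carbon. If it is slow, capture of the oxyallyl cation by trifluoroethanol or Favorskii-type ring contraction can outrun it, and enolisation towards the chlorine-bearing carbon gives no cation at all. The fallback generates the same cation as its silyl ether under aprotic Lewis-acid conditions, ionising at the ether-bearing carbon instead; it sets out from 8 and returns at 16. Acetal exchange of 8 with 2,2-dimethoxypentan-3-one F1 (made from pentane-2,3-dione and trimethyl orthoformate, TsOH, MeOH) under pyridinium tosylate with removal of methanol should give the mixed methyl ketal F2. LiN(iPr)2 and Et3SiCl (THF, −78 °C) then give the (Z)-triethylsilyl enol ether F3 at the only enolisable position. Me3SiOTf (0.1 equiv) in CH2Cl2 at −78 °C ionises the ketal with loss of the methoxy group, and the resulting 2-silyloxy-1-alkoxyallyl cation undergoes the same intramolecular (4+3) cycloaddition to 16 (the known Lewis-acid (4+3) reaction of silyl enol ethers of α-keto acetals with furans).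

Step 11. In the peracid stage the less substituted aldehyde may be oxidised to the carboxylic acid by hydride migration instead of rearranging by carbon migration, and the axial hydroxyl can tie up an aldehyde as a lactol, so that one bridge carbon stays in place. The fallback removes both carbons by oxidative decarboxylation; it sets out from 18 and returns at 21. Pinnick oxidation (NaClO2, NaH2PO4, 2-methyl-2-butene, t-BuOH/H2O) gives the dicarboxylic acid F4. Pb(OAc)4 with pyridine in THF decarboxylates both α-alkoxy acids through their oxocarbenium ions to the bis(acetate) F5. NaBH4 in MeOH then cleaves the anomeric acetates and reduces the liberated keto aldehyde to 21.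

Step 13. Hydrogenation of the tetrasubstituted enol next to the quaternary carbon may be slow, and reduction through the keto tautomer would lose the syn delivery and give the wrong configuration at C-3. The fallback sets the two centres separately by hydride addition and kinetic protonation; it sets out from 23 and returns at 24. NaBH4 (MeOH/CH2Cl2, −40 °C) attacks the ketone from the face opposite the axial C-4a methyl and gives the hydroxy lactone with the correct carbinol, drawn as the C-3 epimer of 24, F6. LiN(iPr)2 (2.5 equiv, THF, −78 °C) then forms the alkoxide enolate, and protonation with 2,6-di-tert-butylphenol from the face opposite the alkoxide and the axial methyl gives 24.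

**Further compounds**

F1 | step 8 | 2,2-dimethoxypentan-3-one | CCC(=O)C(C)(OC)OC
F2 | step 8 | 2-{[(2S,3R,4R)-3-(benzyloxy)-4-(furan-2-yl)pentan-2-yl]oxy}-2-methoxypentan-3-one (both ketal epimers) | C[C@H](OC(C)(OC)C(=O)CC)[C@H](OCc1ccccc1)[C@@H](C)c1ccco1
F3 | step 8 | (Z)-triethylsilyl enol ether of F2 | C/C=C(\O[Si](CC)(CC)CC)C(C)(OC)O[C@@H](C)[C@H](OCc1ccccc1)[C@@H](C)c1ccco1
F4 | step 11 | dicarboxylic acid corresponding to dialdehyde 18 | OC(=O)[C@@H]1O[C@@]2(C(=O)O)[C@H](C)[C@@H](OCc3ccccc3)[C@H](C)O[C@]2(C)[C@H](O)[C@@H]1C
F5 | step 11 | bis(acetate) in which both carboxyl groups of F4 are replaced by acetoxy (anomeric mixture) | CC(=O)OC1OC2(OC(C)=O)[C@H](C)[C@@H](OCc3ccccc3)[C@H](C)O[C@]2(C)[C@H](O)[C@@H]1C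
F6 | step 13 | (3S,4S,4aR,6S,7R,8R,8aS)-7-(benzyloxy)-4-hydroxy-3,4a,6,8-tetramethylhexahydropyrano[3,2-b]pyran-2(3H)-one (C-3 epimer of 24) | C(c3ccccc3)O[C@@H]1[C@@H](C)[C@@H]2OC(=O)[C@@H](C)[C@H](O)[C@@]2(C)O[C@H]1C
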